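**The price.** Ask what each mM of protic impurity costs in ring, and carry that price to the next flask.

| flask | starting material | protic impurity | remark | time |
|---|---|---|---|---|
| cedar | 1 mM (in portions, 2) | 0.20 mM | run made earlier; portions every 1.0 min |  |
| ash | 1 mM (in portions, 2) | 0.71 mM | run made earlier; portions every 1.0 min |  |
| winter | 1.0 mM (in portions, 2) | 0.250 mM | the portions of starting material follow each other after 1.0 min, the first at the start | 2.0 min |
| dawn | 1.0 mM (in portions, 2) | 0.500 mM | the portions of starting material follow each other after 1.0 min, the first at the start | 2.0 min |
| summer | 1.0 mM (in portions, 2) | 1.00 mM | the portions of starting material follow each other after 1.0 min, the first at the start | 2.0 min |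
| dusk | 1.0 mM (in portions, 2) | 2.00 mM | the portions of starting material follow each other after 1.0 min, the first at the start | 2.0 min |

| run | time / s | ring / % | starting material / % |
|---|---|---|---|
| cedar | 10.0 | 14.7 | 18.1 |
| cedar | 30.0 | 16.3 | 3.9 |
| cedar | 60.0 | 10.3 | 0 |
| cedar | 80.0 | 24.3 | 7.5 |
| cedar | 120 | 17.1 | 1.0 |
| ash | 25.0 | 16.1 | 4.9 |
| ash | 50.0 | 11.3 | 0.6 |
| ash | 80.0 | 24.3 | 7.5 |
| ash | 90.0 | 22.1 | 3.2 |
| ash | 120 | 17.1 | 0.2 |

(each reading ± 0.5 percentage points)

* amount of ring at the end, in percent of the starting material charged for winter, dawn, summer, dusk, in this order
* how the row runs (falls, then rises / hardly changes / rises, then falls / rises all the way / falls all the way)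

- "hardly changes" means that all values lie within two and a half points (for a concentration: within two and a half percent of the largest)

**Two extremes.** Suppose first that the impurity is inert: the row then stays flat at the cedar reading of 17.1%. Suppose next an instant quench, where one impurity takes one starting material at once and ring follows what remains. Ash then holds 36.2% of cedar's ring, and dusk, with 2.00 mM of impurity against 1.0 mM of charge, holds none.

**Between them.** Ash reads 17.1% at 120 s, which is more than the instant quench allows, so ash lies near the inert end. But equal readings do not prove zero effect. Two standard deviations of a difference between two readings are 1.4 percentage points, and that could hide across 0.510 mM of [protic impurity]. My reckoning therefore gives an upper estimate, at that width, for the quench sensitivity, the fraction of ring lost per mM of [protic impurity]: 0.162 mM⁻¹. If the loss runs in proportion to [protic impurity], that estimate allows a fall from winter to dusk of 4.9 points, more than the band of 2.5 points for "hardly changes". I expect a row near the cedar reading, but the readings leave its shape open.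

**The forecast.** It gives 17.1%, 17.1%, 17.1% and 17.1%, with the shape hardly changes: “the impurity stays irrelevant”.

**The row.** The flasks give 17.1%, 16.9%, 16.4% and 15.5%, and the shape is hardly changes.

    starting material + protic impurity → quenched substrate (k = 5.70 L mol⁻¹ s⁻¹)
    starting material + ring → side product (k = 4.70 L mol⁻¹ s⁻¹)
    starting material + open dimer → open trimer (k = 140 L mol⁻¹ s⁻¹)
    2 starting material → open dimer (k = 62.0 L mol⁻¹ s⁻¹)
    starting material → ring (k = 0.0570 s⁻¹)
    ring ⇌ isomer of the product (K = 3.40, k = 0.0320 s⁻¹)

From winter to dusk, quenched substrate at 2.00 min rises from 1.45% to 10.6% of the starting material charged. Between the same flasks, the quench sensitivity comes to 0.0535 mM⁻¹, below the upper estimate of 0.162 mM⁻¹. Ring falls 1.6 points across that stretch, inside the band of 2.5 points.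

Readings and results come from a simulation with constants of no real substance, noise included.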